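## Retrosynthetic overview
1. The trans-diol comes from water opening a (3R,4R)-chromene oxide at C4 with inversion. The oxide comes from catalyst-controlled oxygen transfer to a 2,2-dimethylchromene.
2. The pyran ring and the ring B 3'-OH are made in one operation from a 4'-hydroxy-3'-prenylflavanone: ortho-oxygenation to the o-quinone, tautomerisation to the vinyl o-quinone methide, then oxa-6π closure.
3. Ring C and C2 (S) come from chalcone isomerase-catalysed oxa-Michael closure of the unprotected 2'-hydroxychalcone.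
4. The chalcone comes from Claisen–Schmidt union of 2,4-dihydroxyacetophenone with 4-hydroxy-3-prenylbenzaldehyde, which is made by aqueous C-prenylation of 4-hydroxybenzaldehyde.
5. Ring order: A and B are bought, ring C forms in step 3, pyran ring D in step 4, and a transient oxirane is opened to the diol in step 5.

Assumption: the SMILES is read as (2S)-7-hydroxy-2-[(3R,4S)-3,4,8-trihydroxy-2,2-dimethylchroman-6-yl]chroman-4-one (trans-3,4-diol), and recombinant Medicago sativa chalcone isomerase from E. coli expression is taken as an accessible catalyst.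

## Route

Step 1
Reactants: 1 4-hydroxybenzaldehyde; 2 prenyl bromide (1-bromo-3-methylbut-2-ene)
Product: 3 4-hydroxy-3-(3-methylbut-2-en-1-yl)benzaldehyde
Conditions: KOH (1.2 equiv), H2O, rt, 24 h; chromatography
Reagents that add atoms: none
Why: This is ambident phenoxide alkylation, in which water hydrogen-bonds to and shields the phenoxide oxygen so that the soft allylic bromide is taken up at the ortho carbon (C-prenylation, the flask counterpart of an aromatic prenyltransferase) and rearomatisation gives 3; the O-prenyl ether and the 3,5-diprenyl by-product are separable, and no stereocentre is formed.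

Step 2
Reactants: 3 4-hydroxy-3-(3-methylbut-2-en-1-yl)benzaldehyde; 4 2,4-dihydroxyacetophenone
Product: 5 (E)-1-(2,4-dihydroxyphenyl)-3-[4-hydroxy-3-(3-methylbut-2-en-1-yl)phenyl]prop-2-en-1-one
Conditions: KOH (60% aq, 20 equiv), EtOH, 0 to 40 °C, 48 h, Ar; cold 2 M HCl to pH 5
Reagents that add atoms: none
Why: This is a Claisen–Schmidt aldol condensation on the unprotected polyphenoxides, as used for isoliquiritigenin and butein; E1cB dehydration gives only the (E)-enone, the prenyl group is inert to base, and the modest yield falls on cheap material.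

Step 3
Reactants: 5 (E)-1-(2,4-dihydroxyphenyl)-3-[4-hydroxy-3-(3-methylbut-2-en-1-yl)phenyl]prop-2-en-1-one
Product: 6 (2S)-7-hydroxy-2-[4-hydroxy-3-(3-methylbut-2-en-1-yl)phenyl]chroman-4-one
Conditions: recombinant Medicago sativa chalcone isomerase (legume type, cell-free extract), KH2PO4/K2HPO4 buffer 50 mM pH 7.5, 5% DMSO, 25 °C, substrate fed to about 1 mM, 1–2 h; EtOAc extraction at pH 6
Reagents that add atoms: none
Why: This is an enzymatic intramolecular oxa-Michael addition in which the legume enzyme accepts 6'-deoxychalcones and delivers the 2'-phenoxide to a single face of the enone, setting C2 as S; the hydrogen-bonded 2'-OH makes uncatalysed closure negligible at this pH, so there is no racemic background.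

Step 4
Reactants: 6 (2S)-7-hydroxy-2-[4-hydroxy-3-(3-methylbut-2-en-1-yl)phenyl]chroman-4-one
Product: 10 (2S)-7-(triethylsilyloxy)-2-[2,2-dimethyl-8-(triethylsilyloxy)-2H-chromen-6-yl]chroman-4-one, via o-quinone 7 (not isolated), via vinyl o-quinone methide 8 (not isolated), via chromenol 9 (not isolated)
Conditions: IBX (1.0 equiv), DMF (0.02 M), 0 °C to rt, dark, 1 h; 2,6-lutidine (2 equiv), rt, until the red colour fades; imidazole (8 equiv), TESCl (6 equiv), 0 °C to rt
Reagents that add atoms: IBX (2-iodoxybenzoic acid) O=C1OI(=O)(O)c2ccccc12; TESCl (chlorotriethylsilane) CC[Si](Cl)(CC)CC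
Why: Proposed new method: the pentavalent-iodine reagent binds only the electron-rich ring B phenol (the 7-OH is deactivated by the para carbonyl), transfers oxygen to its single free ortho carbon and oxidises on to o-quinone 7 (the known IBX phenol-to-o-quinone oxidation); the doubly activated allylic/benzylic CH2 of the prenyl group is then lost under weak hindered base to give vinyl o-quinone methide 8, which closes irreversibly by oxa-6π electrocyclisation to chromenol 9 (closest known reaction type: the base-catalysed prenylquinone-to-chromenol isomerisation), and silylation in the same flask shields both phenols; no stereocentre is formed, and C2 is retained because only weak bases are present and the para oxygen that could open ring C ends up alkylated.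

Step 5
Reactants: 10 (2S)-7-(triethylsilyloxy)-2-[2,2-dimethyl-8-(triethylsilyloxy)-2H-chromen-6-yl]chroman-4-one
Product: 13 (2S)-7-hydroxy-2-[(3R,4S)-3,4,8-trihydroxy-2,2-dimethylchroman-6-yl]chroman-4-one (target), via epoxide 11 (not isolated), via silylated trans-diol 12 (not isolated)
Conditions: (R,R)-[N,N'-bis(3,5-di-tert-butylsalicylidene)-1,2-cyclohexanediaminato]MnCl (5 mol %), NMO (5 equiv), mCPBA (1.5 equiv), CH2Cl2, −78 °C, 1 h; cold reductive bicarbonate wash; crude 11 in THF/0.5 M aq H2SO4 (3:1), 0 °C to rt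
Reagents that add atoms: mCPBA (3-chloroperoxybenzoic acid) OOC(=O)c1cccc(Cl)c1; water O
Why: This is a Jacobsen–Katsuki epoxidation, for which 2,2-dimethylchromenes are the best substrate class and the (R,R)-catalyst gives the (3R,4R)-oxide under catalyst control, independent of the remote C2; acid-catalysed hydrolysis then brings water in at the O1-stabilised benzylic C4 anti to the C3 oxygen (C3 retained as R, C4 inverted to S, giving the trans-diol), the same dilute acid removes both aryl triethylsilyl ethers, and flavanone C2 is stable to it.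

## Compound list
1 | 4-hydroxybenzaldehyde | O=Cc1ccc(O)cc1 | starting material
2 | prenyl bromide (1-bromo-3-methylbut-2-ene) | CC(C)=CCBr | starting material
3 | 4-hydroxy-3-(3-methylbut-2-en-1-yl)benzaldehyde | CC(C)=CCc1cc(C=O)ccc1O | intermediate
4 | 2,4-dihydroxyacetophenone | CC(=O)c1ccc(O)cc1O | starting material
5 | (E)-1-(2,4-dihydroxyphenyl)-3-[4-hydroxy-3-(3-methylbut-2-en-1-yl)phenyl]prop-2-en-1-one | CC(C)=CCc1cc(/C=C/C(=O)c2ccc(O)cc2O)ccc1O | intermediate
6 | (2S)-7-hydroxy-2-[4-hydroxy-3-(3-methylbut-2-en-1-yl)phenyl]chroman-4-one | CC(C)=CCc1cc([C@@H]2CC(=O)c3ccc(O)cc3O2)ccc1O | intermediate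
7 | 5-[(2S)-7-hydroxy-4-oxochroman-2-yl]-3-(3-methylbut-2-en-1-yl)-1,2-benzoquinone | CC(C)=CCC1=CC([C@@H]2CC(=O)c3ccc(O)cc3O2)=CC(=O)C1=O | intermediate
8 | (6Z)-2-hydroxy-4-[(2S)-7-hydroxy-4-oxochroman-2-yl]-6-(3-methylbut-2-en-1-ylidene)cyclohexa-2,4-dien-1-one | CC(C)=C/C=C1/C=C([C@@H]2CC(=O)c3ccc(O)cc3O2)C=C(O)C1=O | intermediate
9 | (2S)-7-hydroxy-2-(8-hydroxy-2,2-dimethyl-2H-chromen-6-yl)chroman-4-one | CC1(C)C=Cc2cc([C@@H]3CC(=O)c4ccc(O)cc4O3)cc(O)c2O1 | intermediate
10 | (2S)-7-(triethylsilyloxy)-2-[2,2-dimethyl-8-(triethylsilyloxy)-2H-chromen-6-yl]chroman-4-one | CC1(C)C=Cc2cc([C@@H]3CC(=O)c4ccc(O[Si](CC)(CC)CC)cc4O3)cc(O[Si](CC)(CC)CC)c2O1 | intermediate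
11 | (3R,4R)-3,4-epoxide of 10 (cis-fused oxirane on the pyran ring, 2S retained) | CC1(C)Oc2c(O[Si](CC)(CC)CC)cc([C@@H]3CC(=O)c4ccc(O[Si](CC)(CC)CC)cc4O3)cc2[C@H]5O[C@@H]15 | intermediate
12 | (2S)-7-(triethylsilyloxy)-2-[(3R,4S)-3,4-dihydroxy-2,2-dimethyl-8-(triethylsilyloxy)chroman-6-yl]chroman-4-one | CC1(C)Oc2c(O[Si](CC)(CC)CC)cc([C@@H]3CC(=O)c4ccc(O[Si](CC)(CC)CC)cc4O3)cc2[C@H](O)[C@H]1O | intermediate
13 | (2S)-7-hydroxy-2-[(3R,4S)-3,4,8-trihydroxy-2,2-dimethylchroman-6-yl]chroman-4-one | CC1(C)Oc2c(O)cc([C@@H]3CC(=O)c4ccc(O)cc4O3)cc2[C@H](O)[C@H]1O | target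

## Step count
Total step count: 5.
Longest linear sequence: 5 (1 → 3 → 5 → 6 → 10 → 13).

## Steps most likely to fail

**Step 4 (highest risk).**
- Risk: o-quinone 7 can also tautomerise through the flavanone C2–H to a p-quinone methide, which would erode C2 or lead to the flavone. It can also dimerise, and chromenol 9 can be over-oxidised.
- Route: the fallback sets out from 4 and comes back at 9, so C2 is set only after the pyran ring exists.
- Purchased 3,4-dihydroxybenzaldehyde is alkylated at its more acidic 4-OH with 3-chloro-3-methylbut-1-yne (K2CO3, KI, DMF, 60 °C) to 3-hydroxy-4-[(2-methylbut-3-yn-2-yl)oxy]benzaldehyde F1.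
- Heating F1 in N,N-diethylaniline at 190 °C drives aryl propargyl Claisen rearrangement, [1,5]-H shift and oxa-6π closure to 8-hydroxy-2,2-dimethyl-2H-chromene-6-carbaldehyde F2.
- Claisen–Schmidt condensation of F2 with 4 under the KOH/EtOH conditions gives (E)-1-(2,4-dihydroxyphenyl)-3-(8-hydroxy-2,2-dimethyl-2H-chromen-6-yl)prop-2-en-1-one F3.
- Ring C of F3 is closed with the isomerase to give 9, which is silylated (TESCl, imidazole) to 10.

**Step 3.**
- Risk: the ring B prenyl group may not fit the enzyme cleft, and substrate solubility is low.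
- Route: the fallback sets out from 5 and comes back at 6. It replaces enantioselective closure by racemic closure plus kinetic resolution.
- NaOAc in refluxing EtOH cyclises 5 to racemic 7-hydroxy-2-[4-hydroxy-3-(3-methylbut-2-en-1-yl)phenyl]chroman-4-one F4.
- Noyori-type asymmetric transfer hydrogenation with RuCl(p-cymene)[(R,R)-TsDPEN] in HCO2H/Et3N (5:2) is stopped near 50–55% conversion.
- It reduces the matched (2R)-enantiomer to cis-(2R,4R)-2-[4-hydroxy-3-(3-methylbut-2-en-1-yl)phenyl]chromane-4,7-diol F5 and leaves (2S)-ketone 6, which is separated by chromatography.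

**Step 5.**
- Risk: face selectivity may drop next to the bulky 8-silyloxy group, the electron-rich epoxide may open through a free cation to cis/trans mixtures, and liberated phenols may meet residual oxidant.
- Route: the fallback sets out from 10 and comes back at 13. C3 is set by osmylation and C4 by substrate-controlled solvolysis.
- Asymmetric dihydroxylation under base-free conditions uses OsO4 (2 mol %), (DHQ)2PYR and NMO in acetone/H2O at 0 °C, with slow addition of 10.
- This gives (2S)-7-(triethylsilyloxy)-2-[(3R,4R)-3,4-dihydroxy-2,2-dimethyl-8-(triethylsilyloxy)chroman-6-yl]chroman-4-one F6.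
- Treating F6 with 1 M aq H2SO4/THF at 40 °C ionises the benzylic C4–OH and recaptures water anti to the C3–OH, giving the more stable trans (3R,4S) arrangement. The same acid removes both silyl groups to give 13, and residual cis-diol is removed by chromatography.

## Further compounds
F1 | step 4 | 3-hydroxy-4-[(2-methylbut-3-yn-2-yl)oxy]benzaldehyde | C#CC(C)(C)Oc1ccc(C=O)cc1O
F2 | step 4 | 8-hydroxy-2,2-dimethyl-2H-chromene-6-carbaldehyde | CC1(C)C=Cc2cc(C=O)cc(O)c2O1
F3 | step 4 | (E)-1-(2,4-dihydroxyphenyl)-3-(8-hydroxy-2,2-dimethyl-2H-chromen-6-yl)prop-2-en-1-one | CC1(C)C=Cc2cc(/C=C/C(=O)c3ccc(O)cc3O)cc(O)c2O1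
F4 | step 3 | racemic 7-hydroxy-2-[4-hydroxy-3-(3-methylbut-2-en-1-yl)phenyl]chroman-4-one | CC(C)=CCc1cc(C2CC(=O)c3ccc(O)cc3O2)ccc1O
F5 | step 3 | (2R,4R)-2-[4-hydroxy-3-(3-methylbut-2-en-1-yl)phenyl]chromane-4,7-diol | CC(C)=CCc1cc([C@H]2C[C@@H](O)c3ccc(O)cc3O2)ccc1O
F6 | step 5 | (2S)-7-(triethylsilyloxy)-2-[(3R,4R)-3,4-dihydroxy-2,2-dimethyl-8-(triethylsilyloxy)chroman-6-yl]chroman-4-one | CC1(C)Oc2c(O[Si](CC)(CC)CC)cc([C@@H]3CC(=O)c4ccc(O[Si](CC)(CC)CC)cc4O3)cc2[C@@H](O)[C@H]1O
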